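## Analysis of the target

The target 32 is a 2,3-dihydro-1-benzofuran (benzo ring A fused to the dihydrofuran ring O1–C2–C3–C3a–C7a) that carries a 4-hydroxyphenyl group (ring B) on C2, a 2,4-dihydroxybenzoyl group (carbonyl carbon C8, ring C) on C3 and a 3-(2,4-dihydroxyphenyl)-3-oxopropyl chain (ring D) on C5. C2 and C3 are the only stereocentres; both are S and their substituents are trans, the more stable arrangement on this ring. Each centre is labile in its own way: C3–H is benzylic and alpha to the C8 ketone, so it enolises, and O1–C2 is a para-hydroxybenzylic aryl ether that can open to a para-quinone methide under base or ionise under acid. If only one centre is mobile the other steers the mixture back to trans, but if both are mobile together the compound can racemise through the cis isomer, so the two must not be unlocked at the same time before the end. Further sensitive groups are five free phenols, two ortho-hydroxyaryl ketones and a benzylic C–O bond that hydrogenolysis would cut. The difficulty is to fix the absolute configuration of a small ring with two labile centres and to attach the same resorcinyl ketone unit at two different sites without confusing them. The strategy rests on C2: it is the benzylic carbon para to the ring B hydroxyl, so two-electron oxidation of that phenol makes C2 the electrophilic terminus of a para-quinone methide, five atoms away from the ring A phenol oxygen O1.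

## Retrosynthetic reasoning

32 to 31. The five phenols are unmasked last, from the methoxymethyl acetals of 31. Acetals survive aryl-metal reagents, fluoride, periodinane oxidation and palladium, and they leave under acid. That matters because the free target must not meet base, which would make C2 and C3 mobile together.

31 to 30 to 25 and 29. The bond between C5 and the side chain is cut, through enone 30, to aryl bromide 25 and aryl vinyl ketone 29. The cut sits at the arene because a bromine at C5 comes with ring A from the start, is inert until this point and also deactivates ring A in the key step. The whole three-carbon ketone chain then arrives in one coupling. Forward, a Heck reaction must arylate the terminal carbon of 29, and a hydrogenation must saturate only the C=C bond of 30.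

29 to 28 to 26 and 27; 27 to 21 to 20. The vinyl ketone is traced to allylic alcohol 28, and its aryl–carbinol bond is cut to acrolein 26 and Grignard reagent 27. Reagent 27 comes from aryl bromide 21, the bis-acetal of 4-bromoresorcinol 20. This makes 21 the single source of both resorcinyl rings.

25 to 24 to 19 and 21; 19 to 18 to 17 to 16. The C8–ring C bond is cut to aldehyde 19 and the aryl-metal species 22 and 23 derived from 21. The two ketone sites are told apart by order: C8 is built while C5 is still a bromide. Aldehyde 19 comes from alcohol 18, silyl ether 17 and phenol 16. Capping the ring B phenol of 16 locks C2 before C3 becomes enolisable at the aldehyde stage.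

16 to 14 through 15. The O1–C2 bond is cut. Phenol 16 is the adduct of the ring A phenol oxygen to the exocyclic carbon of para-quinone methide 15, which is the two-electron oxidation product of diphenol 14. The cut is made here because the free 4-hydroxyl of ring B, which the target has anyway, activates exactly this C–H bond. C3 can therefore be set beforehand on an open chain, and the ring and the second stereocentre form in one step under control of the first. C8 is held as a silyloxymethyl group so that C3 has no acidifying neighbour and the ring A phenol cannot lactonise.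

14 to 13 to 12 to 11. The two phenols of 14 are traced to the allyl ethers of 13, the silyl ether to alcohol 12, and 12 to imide 11 by reductive removal of the auxiliary. Allyl ethers are the one phenol protection that tolerates enolate chemistry and hydride and still comes off in the presence of an aryl bromide and a silyl ether.

11 to 9 and 3 through 10. The bond between the future C2 and C3 is cut to the enolate 10 of arylacetyl imide 9 and benzylic bromide 3. This is the most reliable way to set a lone benzylic stereocentre, and it puts the two aryl rings where the key step needs them. The forward alkylation must set the R configuration at the future C3.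

9 to 6 and 7; 6 to 4; 3 to 2 to 1. The imide is cut at the N–acyl bond to acid 6 and auxiliary 7. Acid 6 is the allyl ether of commercial acid 4 (through ester 5), and bromide 3 comes from alcohol 1 through allyl ether 2.

## Alternatives that were turned down

Alternative 1: Both aryl–carbonyl bonds (C8 to ring C, and the side-chain carbonyl to ring D) are cut at once. That leads back to the bis(S-phenyl thioester) A1 and two equivalents of 2,4-bis(methoxymethoxy)phenylboronic acid A2. Forward, A1 and A2 would be coupled twice with Pd2(dba)3, tri(2-furyl)phosphine and copper thiophene-2-carboxylate Cu(O2CC4H3S), a thioester–boronic acid ketone synthesis of the Liebeskind–Srogl type. The product is the pentakis(methoxymethyl) ether A3, which is the same compound as 31.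

- For it: both ketones come from one building block in one neutral, base-free operation. That is gentle on the enolisable C3 and far more convergent than the stepwise installation in steps 12 to 19; on this point it is stronger than the chosen route.
- Against it: the step closes no ring and sets no stereocentre, so the problem of making the enantiopure trans-dihydrobenzofuran diacid behind A1 is only postponed to another method.
- Against it: the C3 thioester is a hindered, alpha-aryl secondary acyl group. Its acylpalladium intermediate can lose CO or epimerise through a ketene.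
- Against it: A2 is an ortho-alkoxy, electron-rich boronic acid that is prone to protodeboronation and slow to transmetalate, and it must react completely at two unlike thioesters.
- Comparison: the chosen strategy gives up this convergence. In return its key step builds the ring and C2, and the ketones are formed by carbonyl addition and Heck chemistry, whose behaviour at a hindered centre is easier to foresee.

Alternative 2: The O1–C7a bond is cut, leading back to the syn-aldol Weinreb amide A4 with a 2,5-dibromophenyl group. Forward, CuI, 1,10-phenanthroline and Cs2CO3 would make the C2 alkoxide displace the ortho bromide (an Ullmann-type etherification closing the five-membered ring). The product is the trans Weinreb amide A5.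

- For it: both stereocentres come from a reagent-controlled aldol reaction, so C2 does not depend on substrate control. C3 is already at the carboxyl oxidation level, so the C8 ketone needs one aryl-metal addition instead of the four steps 11, 12, 14 and 15. On both points it is as strong as or stronger than the chosen route.
- Against it: A4 is a beta-hydroxy carbonyl compound with an alpha-aryl group. Hot carbonate can trigger retro-aldol cleavage, which expels a stabilised arylacetamide enolate and destroys both centres, and dehydration to the acrylamide.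
- Against it: a secondary benzylic alkoxide is a weaker partner for copper than a phenoxide, and the second bromide can couple between molecules.
- Comparison: the ring-closing step of this alternative threatens the stereocentres it relies on. In the chosen route the closure runs at 0 °C without base on a substrate whose C3 has no acidifying group, and the nucleophile is a phenol adding to a soft electrophile.

Alternative 3: Ring A is taken apart at C3a–C7a and C4–C5. This leads back to the 3-alkoxy-2-pyrone-6-carboxylate A6, whose ether side chain carries both stereocentres and a terminal alkyne. Forward, heating would bring about an intramolecular Diels–Alder reaction of the pyrone diene with the alkyne, followed by loss of CO2, to give the benzofuran ester A7.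

- For it: ring A and the dihydrofuran ring form together. The substitution pattern of ring A is dictated by the tether, and the thermal, neutral conditions cannot epimerise either centre; on this last point it is at least as safe as the chosen key step.
- Against it: A6 needs a 3-hydroxypyrone O-alkylated at a secondary para-acyloxybenzylic carbon with defined configuration, a centre that ionises easily.
- Against it: an unactivated terminal alkyne is a poor dienophile and calls for high temperature.
- Against it: the ester of A7 must still be turned into the three-carbon aryl ketone chain over several steps, where the chosen route does this by one Heck coupling on a bromide.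
- Comparison: a benzene ring is built that can be bought, so the route is longer both before and after its key step. The chosen route uses a commercial ring A and spends its key step on the bond that carries the stereochemistry.

Key step: step 9

Assumption: compounds 1, 4, 7, 20 and 26 are taken as commercial; 28 is used as the racemate because its carbinol centre disappears in step 17.

## Route

Step 1
Reactants: 1 4-hydroxybenzyl alcohol
Product: 2 [4-(prop-2-en-1-yloxy)phenyl]methanol
Conditions: allyl bromide, K2CO3, acetone, reflux
Reagents that add atoms: allyl bromide, C=CCBr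
Why: Williamson ether synthesis; K2CO3 deprotonates only the phenol, so the benzylic alcohol is left free.

Step 2
Reactants: 2 [4-(prop-2-en-1-yloxy)phenyl]methanol
Product: 3 1-(bromomethyl)-4-(prop-2-en-1-yloxy)benzene
Conditions: PBr3, Et2O, 0 °C
Reagents that add atoms: phosphorus tribromide, BrP(Br)Br
Why: Bromination of a primary benzylic alcohol through its phosphite ester; the low temperature spares the allyl ether, and the reactive bromide is used without storage.

Step 3
Reactants: 4 (5-bromo-2-hydroxyphenyl)acetic acid
Product: 6 [5-bromo-2-(prop-2-en-1-yloxy)phenyl]acetic acid, via allyl ester 5 (not isolated)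
Conditions: allyl bromide, K2CO3, DMF, rt; then 2 M NaOH (aq), MeOH, rt; 1 M HCl work-up
Reagents that add atoms: allyl bromide, C=CCBr; sodium hydroxide, [Na+].[OH-]
Why: Double O-alkylation of carboxylate and phenoxide followed by saponification of the ester only; the aryl allyl ether is inert to hydroxide and blocks lactonisation to the benzofuranone.

Step 4
Reactants: 6 [5-bromo-2-(prop-2-en-1-yloxy)phenyl]acetic acid; 7 (R)-4-benzyl-2-oxazolidinone
Product: 9 (4R)-4-benzyl-3-{[5-bromo-2-(prop-2-en-1-yloxy)phenyl]acetyl}-1,3-oxazolidin-2-one, via mixed pivalic anhydride 8 (not isolated)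
Conditions: pivaloyl chloride, Et3N, THF, −20 °C; then LiCl, 7, −20 °C to rt
Reagents that add atoms: none
Why: N-Acylation of the oxazolidinone by a mixed anhydride, which is attacked at the less hindered arylacetyl carbonyl; the auxiliary centre is not involved.

Step 5
Reactants: 9 (4R)-4-benzyl-3-{[5-bromo-2-(prop-2-en-1-yloxy)phenyl]acetyl}-1,3-oxazolidin-2-one; 3 1-(bromomethyl)-4-(prop-2-en-1-yloxy)benzene
Product: 11 (4R)-4-benzyl-3-{(2R)-2-[5-bromo-2-(prop-2-en-1-yloxy)phenyl]-3-[4-(prop-2-en-1-yloxy)phenyl]propanoyl}-1,3-oxazolidin-2-one, via sodium Z-enolate 10 (not isolated)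
Conditions: NaN(SiMe3)2 (1.05 equiv), THF, −78 °C; then 3, −78 to −30 °C
Reagents that add atoms: none
Why: Evans asymmetric alkylation; the chelated Z-enolate is shielded on the face of the auxiliary benzyl group, so the benzylic bromide enters from the other face and sets the R centre that becomes C3. A minimal excess of base limits re-enolisation of the alpha-aryl product.

Step 6
Reactants: 11 (4R)-4-benzyl-3-{(2R)-2-[5-bromo-2-(prop-2-en-1-yloxy)phenyl]-3-[4-(prop-2-en-1-yloxy)phenyl]propanoyl}-1,3-oxazolidin-2-one
Product: 12 (2R)-2-[5-bromo-2-(prop-2-en-1-yloxy)phenyl]-3-[4-(prop-2-en-1-yloxy)phenyl]propan-1-ol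
Conditions: LiBH4, MeOH (1 equiv), THF, 0 °C
Reagents that add atoms: none
Why: Reductive cleavage of the imide at the exocyclic carbonyl releases the auxiliary; hydride addition at 0 °C should be faster than enolisation, and the aryl bromide and allyl ethers are inert.

Step 7
Reactants: 12 (2R)-2-[5-bromo-2-(prop-2-en-1-yloxy)phenyl]-3-[4-(prop-2-en-1-yloxy)phenyl]propan-1-ol
Product: 13 {[(2R)-2-[5-bromo-2-(prop-2-en-1-yloxy)phenyl]-3-[4-(prop-2-en-1-yloxy)phenyl]propyl]oxy}(tert-butyl)dimethylsilane
Conditions: TBSCl, imidazole, DMF, rt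
Reagents that add atoms: tert-butyldimethylsilyl chloride, CC(C)(C)[Si](C)(C)Cl
Why: Silylation of a primary alcohol; it keeps C8 at the alcohol oxidation level, where C3–H is not acidic.

Step 8
Reactants: 13 {[(2R)-2-[5-bromo-2-(prop-2-en-1-yloxy)phenyl]-3-[4-(prop-2-en-1-yloxy)phenyl]propyl]oxy}(tert-butyl)dimethylsilane
Product: 14 4-bromo-2-[(2R)-1-{[tert-butyl(dimethyl)silyl]oxy}-3-(4-hydroxyphenyl)propan-2-yl]phenol
Conditions: Pd(PPh3)4 (5 mol%), morpholine, THF, rt
Reagents that add atoms: none
Why: Tsuji–Trost deallylation; zerovalent palladium ionises both aryl allyl ethers to π-allyl complexes that morpholine captures. At room temperature with PPh3, insertion into the electron-rich aryl bromide is much slower, and the neutral medium leaves the silyl ether alone.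

Step 9
Reactants: 14 4-bromo-2-[(2R)-1-{[tert-butyl(dimethyl)silyl]oxy}-3-(4-hydroxyphenyl)propan-2-yl]phenol
Product: 16 4-[(2S,3R)-5-bromo-3-({[tert-butyl(dimethyl)silyl]oxy}methyl)-2,3-dihydro-1-benzofuran-2-yl]phenol (trans), via para-quinone methide 15 (not isolated)
Conditions: DDQ (1.0 equiv), CH2Cl2, 0 °C to rt
Reagents that add atoms: none
Why: DDQ forms a charge-transfer complex with the more electron-rich 4-alkylphenol (ring B) and removes a hydride equivalent from the para-benzylic CH2, the future C2, giving para-quinone methide 15 and the hydroquinone of the reagent. The closest known reaction type is the quinone dehydrogenation of 4-alkylphenols to para-quinone methides with trapping by a phenol in the same molecule, as in oxidative flavan and 2-aryl-dihydrobenzofuran syntheses. The ring A phenol oxygen then adds to the exocyclic methide carbon in an oxa-1,6-addition that is 5-exo-trig and is driven by rearomatisation of ring B, forming O1–C2 and the dihydrofuran ring. C2 is the only new stereocentre and is controlled by C3: in the envelope-like transition state the quinone methide ring turns away from the silyloxymethyl group, so the aryl group ends up anti to it, and because the addition can reverse through 15 the trans isomer is also the thermodynamic outcome. C3 cannot epimerise, since it carries no acidifying carbonyl. Site selectivity between the two phenols is needed: the bromine para to the ring A hydroxyl lowers the electron density of that ring, and an ortho-quinone methide through the tertiary C3–H is less favourable than the para-quinone methide at the unhindered CH2. Chemoselectivity against a second dehydrogenation of 16 to the 2-arylbenzofuran is sought with one equivalent of oxidant at low temperature. A two-electron hydride acceptor is preferred to a one-electron oxidant such as Ag2O because ring B has free ortho positions and a free phenoxyl radical would tend to couple.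

Step 10
Reactants: 16 4-[(2S,3R)-5-bromo-3-({[tert-butyl(dimethyl)silyl]oxy}methyl)-2,3-dihydro-1-benzofuran-2-yl]phenol
Product: 17 {[(2S,3R)-5-bromo-2-[4-(methoxymethoxy)phenyl]-2,3-dihydro-1-benzofuran-3-yl]methoxy}(tert-butyl)dimethylsilane
Conditions: MOMCl, i-Pr2NEt, CH2Cl2, 0 °C to rt
Reagents that add atoms: chloromethyl methyl ether, COCCl
Why: O-Alkylation of the phenol; capping ring B removes the hydroxyl that could reopen O1–C2 through the quinone methide, so C2 is locked from here on while C3 is still not enolisable.

Step 11
Reactants: 17 {[(2S,3R)-5-bromo-2-[4-(methoxymethoxy)phenyl]-2,3-dihydro-1-benzofuran-3-yl]methoxy}(tert-butyl)dimethylsilane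
Product: 18 {(2S,3R)-5-bromo-2-[4-(methoxymethoxy)phenyl]-2,3-dihydro-1-benzofuran-3-yl}methanol
Conditions: n-Bu4NF, THF, 0 °C to rt
Reagents that add atoms: none
Why: Fluoride-induced desilylation; the acetal, the aryl bromide and the ring are inert, and no acidic C–H is present for the basic fluoride.

Step 12
Reactants: 18 {(2S,3R)-5-bromo-2-[4-(methoxymethoxy)phenyl]-2,3-dihydro-1-benzofuran-3-yl}methanol
Product: 19 (2S,3S)-5-bromo-2-[4-(methoxymethoxy)phenyl]-2,3-dihydro-1-benzofuran-3-carbaldehyde
Conditions: Dess–Martin periodinane, NaHCO3, CH2Cl2, 0 °C to rt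
Reagents that add atoms: none
Why: Dess–Martin oxidation under buffered, non-basic conditions stops at the aldehyde (the descriptor at C3 changes only because the priorities change). C3 is now enolisable, but with C2 fixed any enolisation returns the more stable trans aldehyde, and ring opening by loss of O1 would be the reverse of a 5-endo-trig closure.

Step 13
Reactants: 20 4-bromoresorcinol
Product: 21 1-bromo-2,4-bis(methoxymethoxy)benzene
Conditions: MOMCl, i-Pr2NEt, CH2Cl2, 0 °C to rt
Reagents that add atoms: chloromethyl methyl ether, COCCl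
Why: O-Alkylation of both phenols; the acetals later stabilise the ortho-metalated arene by chelation.

Step 14
Reactants: 19 (2S,3S)-5-bromo-2-[4-(methoxymethoxy)phenyl]-2,3-dihydro-1-benzofuran-3-carbaldehyde; 21 1-bromo-2,4-bis(methoxymethoxy)benzene
Product: 24 [2,4-bis(methoxymethoxy)phenyl]{(2S,3R)-5-bromo-2-[4-(methoxymethoxy)phenyl]-2,3-dihydro-1-benzofuran-3-yl}methanol (both carbinol epimers), via aryllithium 22 (not isolated), via arylcerium dichloride 23 (not isolated)
Conditions: 21, n-BuLi, THF, −78 °C; CeCl3 (anhydrous), THF, −78 °C; then 19, −78 °C; aq. NH4Cl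
Reagents that add atoms: none
Why: Bromine–lithium exchange followed by transmetalation to cerium gives a strongly nucleophilic but weakly basic aryl reagent. It adds to the enolisable alpha-aryl aldehyde and does not exchange with the C5 bromide; the new carbinol centre is formed without control and is removed in step 15.

Step 15
Reactants: 24 [2,4-bis(methoxymethoxy)phenyl]{(2S,3R)-5-bromo-2-[4-(methoxymethoxy)phenyl]-2,3-dihydro-1-benzofuran-3-yl}methanol
Product: 25 [2,4-bis(methoxymethoxy)phenyl]{(2S,3S)-5-bromo-2-[4-(methoxymethoxy)phenyl]-2,3-dihydro-1-benzofuran-3-yl}methanone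
Conditions: Dess–Martin periodinane, NaHCO3, CH2Cl2, rt
Reagents that add atoms: none
Why: Dess–Martin oxidation of a benzylic secondary alcohol; both epimers converge on the ketone, and with C2 locked the trans arrangement at C3 is the stable one.

Step 16
Reactants: 21 1-bromo-2,4-bis(methoxymethoxy)benzene; 26 acrolein
Product: 28 1-[2,4-bis(methoxymethoxy)phenyl]prop-2-en-1-ol (racemic), via arylmagnesium bromide 27 (not isolated)
Conditions: Mg turnings, I2 (cat.), THF, rt to 45 °C; then 26, −78 to 0 °C; aq. NH4Cl
Reagents that add atoms: none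
Why: Grignard formation by insertion of magnesium into the C–Br bond, then 1,2-addition of the arylmagnesium bromide to the aldehyde carbonyl of the enal at low temperature. The magnesium reagent is chosen here because it is a weaker base and a poorer initiator of anionic polymerisation of acrolein than an aryllithium, and the ortho acetal oxygen stabilises it by chelation.

Step 17
Reactants: 28 1-[2,4-bis(methoxymethoxy)phenyl]prop-2-en-1-ol
Product: 29 1-[2,4-bis(methoxymethoxy)phenyl]prop-2-en-1-one
Conditions: Dess–Martin periodinane, NaHCO3, CH2Cl2, 0 °C; used at once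
Reagents that add atoms: none
Why: Dess–Martin oxidation of a benzylic and allylic alcohol; the aryl vinyl ketone is kept cold and used directly to avoid polymerisation.

Step 18
Reactants: 25 [2,4-bis(methoxymethoxy)phenyl]{(2S,3S)-5-bromo-2-[4-(methoxymethoxy)phenyl]-2,3-dihydro-1-benzofuran-3-yl}methanone; 29 1-[2,4-bis(methoxymethoxy)phenyl]prop-2-en-1-one
Product: 30 (2E)-1-[2,4-bis(methoxymethoxy)phenyl]-3-{(2S,3S)-3-[2,4-bis(methoxymethoxy)benzoyl]-2-[4-(methoxymethoxy)phenyl]-2,3-dihydro-1-benzofuran-5-yl}prop-2-en-1-one
Conditions: Pd2(dba)3 (2.5 mol%), [HP(t-Bu)3]BF4 (10 mol%), Cy2NMe, 1,4-dioxane, 50–70 °C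
Reagents that add atoms: none
Why: Mizoroki–Heck reaction; zerovalent palladium with the bulky, electron-rich P(t-Bu)3 inserts into the electron-rich C5–Br bond, the enone inserts with the aryl group going to its unsubstituted carbon, and syn beta-hydride elimination gives the E-enone. The mild temperature and hindered amine spare the vinyl ketone, and enolisation at C3 can only return the trans isomer.

Step 19
Reactants: 30 (2E)-1-[2,4-bis(methoxymethoxy)phenyl]-3-{(2S,3S)-3-[2,4-bis(methoxymethoxy)benzoyl]-2-[4-(methoxymethoxy)phenyl]-2,3-dihydro-1-benzofuran-5-yl}prop-2-en-1-one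
Product: 31 1-[2,4-bis(methoxymethoxy)phenyl]-3-{(2S,3S)-3-[2,4-bis(methoxymethoxy)benzoyl]-2-[4-(methoxymethoxy)phenyl]-2,3-dihydro-1-benzofuran-5-yl}propan-1-one
Conditions: H2 (1 atm), RhCl(PPh3)3 (10 mol%), toluene/EtOH, rt to 40 °C
Reagents that add atoms: none
Why: Homogeneous hydrogenation with Wilkinson's catalyst saturates the disubstituted enone C=C bond; the aryl ketones, the acetals and the benzylic O1–C2 bond, which heterogeneous palladium could cleave, are not touched.

Step 20
Reactants: 31 1-[2,4-bis(methoxymethoxy)phenyl]-3-{(2S,3S)-3-[2,4-bis(methoxymethoxy)benzoyl]-2-[4-(methoxymethoxy)phenyl]-2,3-dihydro-1-benzofuran-5-yl}propan-1-one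
Product: 32 1-(2,4-dihydroxyphenyl)-3-[(2S,3S)-3-(2,4-dihydroxybenzoyl)-2-(4-hydroxyphenyl)-2,3-dihydro-1-benzofuran-5-yl]propan-1-one
Conditions: 3 M HCl (aq)/MeOH, 45 °C
Reagents that add atoms: none
Why: Acid-catalysed acetal exchange with methanol frees all five phenols, the two ortho to the carbonyls first. The medium is kept non-basic because in the free target both centres would be mobile under base, while ionisation of O1–C2 under acid is disfavoured by the electron-withdrawing C8 carbonyl next to C2.

## Compound list

1 | 4-hydroxybenzyl alcohol | OCc1ccc(O)cc1 | starting material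
2 | [4-(prop-2-en-1-yloxy)phenyl]methanol | OCc1ccc(OCC=C)cc1 | intermediate
3 | 1-(bromomethyl)-4-(prop-2-en-1-yloxy)benzene | BrCc1ccc(OCC=C)cc1 | intermediate
4 | (5-bromo-2-hydroxyphenyl)acetic acid | OC(=O)Cc1cc(Br)ccc1O | starting material
5 | prop-2-en-1-yl [5-bromo-2-(prop-2-en-1-yloxy)phenyl]acetate | C=CCOC(=O)Cc1cc(Br)ccc1OCC=C | intermediate
6 | [5-bromo-2-(prop-2-en-1-yloxy)phenyl]acetic acid | OC(=O)Cc1cc(Br)ccc1OCC=C | intermediate
7 | (R)-4-benzyl-2-oxazolidinone | O=C1N[C@H](Cc2ccccc2)CO1 | starting material
8 | [5-bromo-2-(prop-2-en-1-yloxy)phenyl]acetic 2,2-dimethylpropanoic anhydride | CC(C)(C)C(=O)OC(=O)Cc1cc(Br)ccc1OCC=C | intermediate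
9 | (4R)-4-benzyl-3-{[5-bromo-2-(prop-2-en-1-yloxy)phenyl]acetyl}-1,3-oxazolidin-2-one | C=CCOc1ccc(Br)cc1CC(=O)N1[C@H](Cc2ccccc2)COC1=O | intermediate
10 | sodium (Z)-enolate of 9 | C=CCOc1ccc(Br)cc1/C=C(\[O-])N1[C@H](Cc2ccccc2)COC1=O.[Na+] | intermediate
11 | (4R)-4-benzyl-3-{(2R)-2-[5-bromo-2-(prop-2-en-1-yloxy)phenyl]-3-[4-(prop-2-en-1-yloxy)phenyl]propanoyl}-1,3-oxazolidin-2-one | C=CCOc1ccc(Br)cc1[C@@H](Cc1ccc(OCC=C)cc1)C(=O)N1[C@H](Cc2ccccc2)COC1=O | intermediate
12 | (2R)-2-[5-bromo-2-(prop-2-en-1-yloxy)phenyl]-3-[4-(prop-2-en-1-yloxy)phenyl]propan-1-ol | C=CCOc1ccc(Br)cc1[C@@H](Cc1ccc(OCC=C)cc1)CO | intermediate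
13 | {[(2R)-2-[5-bromo-2-(prop-2-en-1-yloxy)phenyl]-3-[4-(prop-2-en-1-yloxy)phenyl]propyl]oxy}(tert-butyl)dimethylsilane | C=CCOc1ccc(Br)cc1[C@@H](Cc1ccc(OCC=C)cc1)CO[Si](C)(C)C(C)(C)C | intermediate
14 | 4-bromo-2-[(2R)-1-{[tert-butyl(dimethyl)silyl]oxy}-3-(4-hydroxyphenyl)propan-2-yl]phenol | Oc1ccc(Br)cc1[C@H](CO[Si](C)(C)C(C)(C)C)Cc1ccc(O)cc1 | intermediate
15 | 4-[(2R)-2-(5-bromo-2-hydroxyphenyl)-3-{[tert-butyl(dimethyl)silyl]oxy}propylidene]cyclohexa-2,5-dien-1-one | Oc1ccc(Br)cc1[C@H](CO[Si](C)(C)C(C)(C)C)C=C1C=CC(=O)C=C1 | intermediate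
16 | 4-[(2S,3R)-5-bromo-3-({[tert-butyl(dimethyl)silyl]oxy}methyl)-2,3-dihydro-1-benzofuran-2-yl]phenol | Brc1ccc2c(c1)[C@H](CO[Si](C)(C)C(C)(C)C)[C@@H](c1ccc(O)cc1)O2 | intermediate
17 | {[(2S,3R)-5-bromo-2-[4-(methoxymethoxy)phenyl]-2,3-dihydro-1-benzofuran-3-yl]methoxy}(tert-butyl)dimethylsilane | Brc1ccc2c(c1)[C@H](CO[Si](C)(C)C(C)(C)C)[C@@H](c1ccc(OCOC)cc1)O2 | intermediate
18 | {(2S,3R)-5-bromo-2-[4-(methoxymethoxy)phenyl]-2,3-dihydro-1-benzofuran-3-yl}methanol | Brc1ccc2c(c1)[C@H](CO)[C@@H](c1ccc(OCOC)cc1)O2 | intermediate
19 | (2S,3S)-5-bromo-2-[4-(methoxymethoxy)phenyl]-2,3-dihydro-1-benzofuran-3-carbaldehyde | Brc1ccc2c(c1)[C@H](C=O)[C@@H](c1ccc(OCOC)cc1)O2 | intermediate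
20 | 4-bromoresorcinol | Oc1ccc(Br)c(O)c1 | starting material
21 | 1-bromo-2,4-bis(methoxymethoxy)benzene | COCOc1ccc(Br)c(OCOC)c1 | intermediate
22 | [2,4-bis(methoxymethoxy)phenyl]lithium | [Li]c1ccc(OCOC)cc1OCOC | intermediate
23 | dichloro[2,4-bis(methoxymethoxy)phenyl]cerium | Cl[Ce](Cl)c1ccc(OCOC)cc1OCOC | intermediate
24 | [2,4-bis(methoxymethoxy)phenyl]{(2S,3R)-5-bromo-2-[4-(methoxymethoxy)phenyl]-2,3-dihydro-1-benzofuran-3-yl}methanol, both epimers at the carbinol carbon | Brc1ccc2c(c1)[C@H](C(O)c1ccc(OCOC)cc1OCOC)[C@@H](c1ccc(OCOC)cc1)O2 | intermediate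
25 | [2,4-bis(methoxymethoxy)phenyl]{(2S,3S)-5-bromo-2-[4-(methoxymethoxy)phenyl]-2,3-dihydro-1-benzofuran-3-yl}methanone | Brc1ccc2c(c1)[C@H](C(=O)c1ccc(OCOC)cc1OCOC)[C@@H](c1ccc(OCOC)cc1)O2 | intermediate
26 | acrolein | C=CC=O | starting material
27 | bromo[2,4-bis(methoxymethoxy)phenyl]magnesium | Br[Mg]c1ccc(OCOC)cc1OCOC | intermediate
28 | 1-[2,4-bis(methoxymethoxy)phenyl]prop-2-en-1-ol (racemic) | C=CC(O)c1ccc(OCOC)cc1OCOC | intermediate
29 | 1-[2,4-bis(methoxymethoxy)phenyl]prop-2-en-1-one | C=CC(=O)c1ccc(OCOC)cc1OCOC | intermediate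
30 | (2E)-1-[2,4-bis(methoxymethoxy)phenyl]-3-{(2S,3S)-3-[2,4-bis(methoxymethoxy)benzoyl]-2-[4-(methoxymethoxy)phenyl]-2,3-dihydro-1-benzofuran-5-yl}prop-2-en-1-one | O=C(/C=C/c1ccc2c(c1)[C@H](C(=O)c1ccc(OCOC)cc1OCOC)[C@@H](c1ccc(OCOC)cc1)O2)c1ccc(OCOC)cc1OCOC | intermediate
31 | 1-[2,4-bis(methoxymethoxy)phenyl]-3-{(2S,3S)-3-[2,4-bis(methoxymethoxy)benzoyl]-2-[4-(methoxymethoxy)phenyl]-2,3-dihydro-1-benzofuran-5-yl}propan-1-one | O=C(CCc1ccc2c(c1)[C@H](C(=O)c1ccc(OCOC)cc1OCOC)[C@@H](c1ccc(OCOC)cc1)O2)c1ccc(OCOC)cc1OCOC | intermediate
32 | 1-(2,4-dihydroxyphenyl)-3-[(2S,3S)-3-(2,4-dihydroxybenzoyl)-2-(4-hydroxyphenyl)-2,3-dihydro-1-benzofuran-5-yl]propan-1-one | O=C(CCc1ccc2c(c1)[C@H](C(=O)c1ccc(O)cc1O)[C@@H](c1ccc(O)cc1)O2)c1ccc(O)cc1O | target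

## Step count and least certain steps

Total step count: 20. Longest linear sequence: 15 steps (steps 3 to 12, 14, 15, 18, 19 and 20, from compound 4).

Step 9 (key step). The most likely failures are a second dehydrogenation of the product towards the aromatic benzofuran, oxidation starting at ring A or at the C3–H bond, and oligomerisation of the quinone methide before the phenol closes on it. All follow from the fact that the oxidant cannot tell the wanted benzylic C–H from other electron-rich sites once the first product is present.

The fallback reaches the same quinone methide by dehydration instead of oxidation; it sets out from acid 6 and comes back to the route at 16.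
- Acid 6 would be joined (pivaloyl chloride, Et3N, LiCl) to commercial (S)-4-benzyl-2-oxazolidinone to give (4S)-4-benzyl-3-{[5-bromo-2-(prop-2-en-1-yloxy)phenyl]acetyl}-1,3-oxazolidin-2-one F1.
- Its dibutylboron Z-enolate (Bu2BOTf, i-Pr2NEt, CH2Cl2, −78 to 0 °C) would add to commercial 4-(prop-2-en-1-yloxy)benzaldehyde to give the syn-aldol adduct (4S)-4-benzyl-3-{(2S,3S)-2-[5-bromo-2-(prop-2-en-1-yloxy)phenyl]-3-hydroxy-3-[4-(prop-2-en-1-yloxy)phenyl]propanoyl}-1,3-oxazolidin-2-one F2. The boron aldol reaction uses the enolate face opposite to that of the alkylation, which is why the enantiomeric auxiliary gives the same configuration at the future C3.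
- LiBH4 would give (1S,2R)-2-[5-bromo-2-(prop-2-en-1-yloxy)phenyl]-1-[4-(prop-2-en-1-yloxy)phenyl]propane-1,3-diol F3.
- TBSCl and imidazole at 0 °C would give the primary silyl ether (1S,2R)-2-[5-bromo-2-(prop-2-en-1-yloxy)phenyl]-3-{[tert-butyl(dimethyl)silyl]oxy}-1-[4-(prop-2-en-1-yloxy)phenyl]propan-1-ol F4.
- Pd(PPh3)4 and morpholine would give 4-bromo-2-[(1S,2R)-3-{[tert-butyl(dimethyl)silyl]oxy}-1-hydroxy-1-(4-hydroxyphenyl)propan-2-yl]phenol F5.
- With a trace of acid (pyridinium p-toluenesulfonate, CH2Cl2, rt) the para-hydroxybenzylic alcohol of F5 would lose water to quinone methide 15, which closes to 16. The carbinol configuration is lost on the way and C3 again dictates the trans ring; no oxidant is present, so over-oxidation cannot occur.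

Step 18. The vinyl ketone 29 may polymerise or add the amine base before the slow insertion of palladium into the electron-rich, para-alkoxy aryl bromide has taken place, so that the coupling stalls.

The fallback replaces the Heck reaction by a B-alkyl Suzuki–Miyaura coupling; it sets out from 28 and 25 and comes back at 31, so that step 19 is not needed either.
- Alcohol 28 would be silylated (TBSCl, imidazole) to tert-butyl({1-[2,4-bis(methoxymethoxy)phenyl]prop-2-en-1-yl}oxy)dimethylsilane F8.
- Hydroboration with 9-borabicyclo[3.3.1]nonane in THF would give the primary alkylborane 9-{3-[2,4-bis(methoxymethoxy)phenyl]-3-{[tert-butyl(dimethyl)silyl]oxy}propyl}-9-borabicyclo[3.3.1]nonane F9, used without isolation after the excess hydride is quenched with water.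
- Coupling with 25 (PdCl2(dppf), K3PO4 (aq), DMF/THF, 60 °C) would give [2,4-bis(methoxymethoxy)phenyl]{(2S,3S)-5-(3-[2,4-bis(methoxymethoxy)phenyl]-3-{[tert-butyl(dimethyl)silyl]oxy}propyl)-2-[4-(methoxymethoxy)phenyl]-2,3-dihydro-1-benzofuran-3-yl}methanone F10.
- n-Bu4NF would give the alcohol [2,4-bis(methoxymethoxy)phenyl]{(2S,3S)-5-{3-[2,4-bis(methoxymethoxy)phenyl]-3-hydroxypropyl}-2-[4-(methoxymethoxy)phenyl]-2,3-dihydro-1-benzofuran-3-yl}methanone F11, and Dess–Martin periodinane would oxidise F11 to 31.

Step 14. The aryl-metal reagent may deprotonate the alpha-aryl aldehyde instead of adding to it, which leads to recovered or self-condensed aldehyde. The aldehyde 19 itself may also degrade on handling, because its C3–H is doubly activated.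

The fallback avoids the aldehyde oxidation level; it sets out from alcohol 18 and comes back at ketone 25, so that step 15 is not needed.
- Alcohol 18 would be oxidised directly (TEMPO cat., PhI(OAc)2, MeCN/H2O) to (2S,3S)-5-bromo-2-[4-(methoxymethoxy)phenyl]-2,3-dihydro-1-benzofuran-3-carboxylic acid F6.
- F6 would be converted (N,O-dimethylhydroxylamine hydrochloride, EDC hydrochloride, i-Pr2NEt, CH2Cl2) into (2S,3S)-5-bromo-N-methoxy-2-[4-(methoxymethoxy)phenyl]-N-methyl-2,3-dihydro-1-benzofuran-3-carboxamide F7, which is the same compound as A5.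
- Aryllithium 22, made from 21 and n-BuLi in THF at −78 °C, would add once to F7 through the stable chelate and give 25 on work-up. Deprotonation of the amide would only return F7 on quenching.

Step 19. Reduction of the aryl-conjugated enone at rhodium may be slow, and forcing it with a more active catalyst would bring hydrogenolysis of the benzylic O1–C2 bond or reduction of a ketone.

The fallback never forms the enone; it sets out from 25 and 28 and comes back at 31. Bromide 25 would be coupled with allylic alcohol 28 under phosphine-free Heck conditions (Pd(OAc)2, n-Bu4NCl, NaHCO3, DMF, 90 °C). After arylation of the terminal carbon, palladium hydride elimination towards the carbinol carbon gives the enol and so the saturated ketone 31 directly. No new compound is made.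

## Further compounds

F1 | step 9 | (4S)-4-benzyl-3-{[5-bromo-2-(prop-2-en-1-yloxy)phenyl]acetyl}-1,3-oxazolidin-2-one | C=CCOc1ccc(Br)cc1CC(=O)N1[C@@H](Cc2ccccc2)COC1=O
F2 | step 9 | (4S)-4-benzyl-3-{(2S,3S)-2-[5-bromo-2-(prop-2-en-1-yloxy)phenyl]-3-hydroxy-3-[4-(prop-2-en-1-yloxy)phenyl]propanoyl}-1,3-oxazolidin-2-one | C=CCOc1ccc(Br)cc1[C@H](C(=O)N1[C@@H](Cc2ccccc2)COC1=O)[C@H](O)c1ccc(OCC=C)cc1
F3 | step 9 | (1S,2R)-2-[5-bromo-2-(prop-2-en-1-yloxy)phenyl]-1-[4-(prop-2-en-1-yloxy)phenyl]propane-1,3-diol | C=CCOc1ccc(Br)cc1[C@H](CO)[C@H](O)c1ccc(OCC=C)cc1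
F4 | step 9 | (1S,2R)-2-[5-bromo-2-(prop-2-en-1-yloxy)phenyl]-3-{[tert-butyl(dimethyl)silyl]oxy}-1-[4-(prop-2-en-1-yloxy)phenyl]propan-1-ol | C=CCOc1ccc(Br)cc1[C@H](CO[Si](C)(C)C(C)(C)C)[C@H](O)c1ccc(OCC=C)cc1
F5 | step 9 | 4-bromo-2-[(1S,2R)-3-{[tert-butyl(dimethyl)silyl]oxy}-1-hydroxy-1-(4-hydroxyphenyl)propan-2-yl]phenol | Oc1ccc(Br)cc1[C@H](CO[Si](C)(C)C(C)(C)C)[C@H](O)c1ccc(O)cc1
F6 | step 14 | (2S,3S)-5-bromo-2-[4-(methoxymethoxy)phenyl]-2,3-dihydro-1-benzofuran-3-carboxylic acid | Brc1ccc2c(c1)[C@H](C(O)=O)[C@@H](c1ccc(OCOC)cc1)O2
F7 | step 14 | (2S,3S)-5-bromo-N-methoxy-2-[4-(methoxymethoxy)phenyl]-N-methyl-2,3-dihydro-1-benzofuran-3-carboxamide | Brc1ccc2c(c1)[C@H](C(=O)N(C)OC)[C@@H](c1ccc(OCOC)cc1)O2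
F8 | step 18 | tert-butyl({1-[2,4-bis(methoxymethoxy)phenyl]prop-2-en-1-yl}oxy)dimethylsilane (racemic) | C=CC(O[Si](C)(C)C(C)(C)C)c1ccc(OCOC)cc1OCOC
F9 | step 18 | 9-{3-[2,4-bis(methoxymethoxy)phenyl]-3-{[tert-butyl(dimethyl)silyl]oxy}propyl}-9-borabicyclo[3.3.1]nonane | CC(C)(C)[Si](C)(C)OC(CCB1C2CCCC1CCC2)c1ccc(OCOC)cc1OCOC
F10 | step 18 | [2,4-bis(methoxymethoxy)phenyl]{(2S,3S)-5-(3-[2,4-bis(methoxymethoxy)phenyl]-3-{[tert-butyl(dimethyl)silyl]oxy}propyl)-2-[4-(methoxymethoxy)phenyl]-2,3-dihydro-1-benzofuran-3-yl}methanone | CC(C)(C)[Si](C)(C)OC(CCc1ccc2c(c1)[C@H](C(=O)c1ccc(OCOC)cc1OCOC)[C@@H](c1ccc(OCOC)cc1)O2)c1ccc(OCOC)cc1OCOC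
F11 | step 18 | [2,4-bis(methoxymethoxy)phenyl]{(2S,3S)-5-{3-[2,4-bis(methoxymethoxy)phenyl]-3-hydroxypropyl}-2-[4-(methoxymethoxy)phenyl]-2,3-dihydro-1-benzofuran-3-yl}methanone | OC(CCc1ccc2c(c1)[C@H](C(=O)c1ccc(OCOC)cc1OCOC)[C@@H](c1ccc(OCOC)cc1)O2)c1ccc(OCOC)cc1OCOC
F0 | step 19 | none | none
A1 | alternative 1 | S-phenyl (2S,3S)-2-[4-(methoxymethoxy)phenyl]-5-[3-oxo-3-(phenylsulfanyl)propyl]-2,3-dihydro-1-benzofuran-3-carbothioate | O=C(CCc1ccc2c(c1)[C@H](C(=O)Sc1ccccc1)[C@@H](c1ccc(OCOC)cc1)O2)Sc1ccccc1
A2 | alternative 1 | [2,4-bis(methoxymethoxy)phenyl]boronic acid | OB(O)c1ccc(OCOC)cc1OCOC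
A3 | alternative 1 | 1-[2,4-bis(methoxymethoxy)phenyl]-3-{(2S,3S)-3-[2,4-bis(methoxymethoxy)benzoyl]-2-[4-(methoxymethoxy)phenyl]-2,3-dihydro-1-benzofuran-5-yl}propan-1-one | O=C(CCc1ccc2c(c1)[C@H](C(=O)c1ccc(OCOC)cc1OCOC)[C@@H](c1ccc(OCOC)cc1)O2)c1ccc(OCOC)cc1OCOC
A4 | alternative 2 | (2S,3S)-2-(2,5-dibromophenyl)-3-hydroxy-N-methoxy-3-[4-(methoxymethoxy)phenyl]-N-methylpropanamide | Brc1ccc(Br)c(c1)[C@H](C(=O)N(C)OC)[C@H](O)c1ccc(OCOC)cc1
A5 | alternative 2 | (2S,3S)-5-bromo-N-methoxy-2-[4-(methoxymethoxy)phenyl]-N-methyl-2,3-dihydro-1-benzofuran-3-carboxamide | Brc1ccc2c(c1)[C@H](C(=O)N(C)OC)[C@@H](c1ccc(OCOC)cc1)O2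
A6 | alternative 3 | methyl 3-{[(1S,2R)-2-({[tert-butyl(dimethyl)silyl]oxy}methyl)-1-{4-[(2,2-dimethylpropanoyl)oxy]phenyl}but-3-yn-1-yl]oxy}-2-oxo-2H-pyran-6-carboxylate | C#C[C@H](CO[Si](C)(C)C(C)(C)C)[C@@H](c1ccc(OC(=O)C(C)(C)C)cc1)OC1=CC=C(C(=O)OC)OC1=O
A7 | alternative 3 | methyl (2S,3R)-3-({[tert-butyl(dimethyl)silyl]oxy}methyl)-2-{4-[(2,2-dimethylpropanoyl)oxy]phenyl}-2,3-dihydro-1-benzofuran-5-carboxylate | COC(=O)c1ccc2c(c1)[C@H](CO[Si](C)(C)C(C)(C)C)[C@@H](c1ccc(OC(=O)C(C)(C)C)cc1)O2
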